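The plan rests on one disconnection: the terminal oxirane is opened up at its CH2 (C-3), cutting the C-2–C-3 and C-3–O-1 bonds, because the quaternary C-2 already carries the aryl ring and the CH2OAc arm and is therefore a ketone carbon in disguise. A catalytic asymmetric Corey–Chaykovsky methylene transfer makes both bonds, closes the three-membered ring and sets the single stereocentre in one operation. Its precursor is the aryl acetoxymethyl ketone in which the phenol and the benzylic alcohol are both triisopropylsilyl (TIPS) ethers; four routine steps lead to it, and one fluoride-triggered silyl-to-isobutyryl exchange leads from the epoxide to the target.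

Key step: step 5

Assumption: the (S)-binaphthoxide complex is written for step 5 on the premise that it places the methylene on the face of ketone 8 that is Si (O > CH2OAc > aryl), which is spatially the Re face of an aryl methyl ketone; if a pilot run shows the opposite sense, the (R)-binaphthoxide complex is used and nothing else changes.

Step 1
Reactants: 1 4-bromo-3-hydroxybenzoic acid
Product: 2 (4-bromo-3-hydroxyphenyl)methanol
Conditions: BH3·THF (3.5 equiv), THF, 0 °C to reflux; then aq. HCl
Reagents that add atoms: none
Why: Borane reduction of a carboxylic acid runs through the acyloxyborane and is chemoselective for CO2H over the aryl bromide, the phenol being returned from its borate on acidic work-up.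

Step 2
Reactants: 2 (4-bromo-3-hydroxyphenyl)methanol
Product: 3 [2-bromo-5-({[tri(propan-2-yl)silyl]oxy}methyl)phenoxy]tri(propan-2-yl)silane
Conditions: i-Pr3SiCl (2.5 equiv), imidazole (5 equiv), DMF, rt to 40 °C
Reagents that add atoms: triisopropylsilyl chloride, CC(C)[Si](Cl)(C(C)C)C(C)C
Why: Imidazole-promoted O-silylation caps the phenol and the primary alcohol with one reagent, and the bulky TIPS group is chosen for the phenol because it resists oxygen-to-carbon and oxygen-to-oxygen silyl shifts when a carbanion or an alkoxide later sits next to it.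

Step 3
Reactants: 3 [2-bromo-5-({[tri(propan-2-yl)silyl]oxy}methyl)phenoxy]tri(propan-2-yl)silane; 4 2-chloro-N-methoxy-N-methylacetamide
Product: 7 2-chloro-1-{2-[(triisopropylsilyl)oxy]-4-{[(triisopropylsilyl)oxy]methyl}phenyl}ethan-1-one, via aryllithium 5 (not isolated), via lithium hemiaminal alkoxide 6 (not isolated)
Conditions: n-BuLi (1.05 equiv), THF, −78 °C; then 4 (1.3 equiv), −78 °C; aq. NH4Cl
Reagents that add atoms: none
Why: Bromine–lithium exchange followed by a Weinreb ketone synthesis, in which the aryllithium adds once to the amide, the chelated tetrahedral lithium alkoxide survives until the quench, and at −78 °C neither the C–Cl bond nor the ortho silyl ether is touched.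

Step 4
Reactants: 7 2-chloro-1-{2-[(triisopropylsilyl)oxy]-4-{[(triisopropylsilyl)oxy]methyl}phenyl}ethan-1-one
Product: 8 2-oxo-2-{2-[(triisopropylsilyl)oxy]-4-{[(triisopropylsilyl)oxy]methyl}phenyl}ethyl acetate
Conditions: KOAc (2 equiv), NaI (10 mol %), acetone, rt to 40 °C
Reagents that add atoms: potassium acetate, CC(=O)[O-].[K+]
Why: SN2 displacement of a phenacyl-type chloride by acetate under iodide catalysis is fast because the adjacent carbonyl activates the C–Cl bond, and the dry, weakly basic medium leaves both silyl ethers in place.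

Step 5
Reactants: 8 2-oxo-2-{2-[(triisopropylsilyl)oxy]-4-{[(triisopropylsilyl)oxy]methyl}phenyl}ethyl acetate; 9 trimethylsulfoxonium iodide
Product: 12 [(2S)-2-{2-[(triisopropylsilyl)oxy]-4-{[(triisopropylsilyl)oxy]methyl}phenyl}oxiran-2-yl]methyl acetate, via dimethyloxosulfonium methylide 10 (not isolated), via sulfoxonium betaine 11 (not isolated)
Conditions: 9 (1.3 equiv), NaH (1.2 equiv), THF, reflux; this ylide solution then added slowly to 8, LaLi3[(S)-1,1'-binaphthalene-2,2'-diolate]3 (5 mol %), [2,4,6-(MeO)3C6H2]3P=O (5 mol %), molecular sieves 5 Å, THF, rt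
Reagents that add atoms: none
Why: Proposed new method: sulfoxonium-ylide methylene transfer catalysed by LaLi3(binaphthoxide)3 and a triarylphosphine oxide is established for aryl methyl ketones, which is the closest known reaction type, and is extended here to an alpha-acyloxymethyl aryl ketone, a substrate class on which it has not been shown and in which CH2OAc takes the place of CH3 as the small flank. The ylide carbon of 10 adds to the ketone held on the Lewis-acidic La/Li framework (trivalent lanthanum) to give betaine 11 (C-2–C-3 bond), whose alkoxide then expels dimethyl sulfoxide from the neighbouring CH2 (C-3–O-1 bond). That closure is a 3-exo-tet displacement and forms the oxirane. The stereocentre C-2 is set under catalyst control by the (S)-binaphthoxide ligands, which must steer the ylide to the Si face of the carbonyl by telling the flat aryl group from the unbranched CH2OAc arm. The step needs enantioface selectivity and ketone-over-ester chemoselectivity: the metal-bound ketone is the most electrophilic carbonyl, the acetate is an unactivated alkyl ester, and the phenol oxygen carries a bulky silyl group, so neither the ylide nor the betaine alkoxide finds an aryl ester to attack. The chief hazard is deprotonation at the CH2OAc carbon by the ylide or the basic catalyst, which slow addition of the ylide is meant to limit.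

Step 6
Reactants: 12 [(2S)-2-{2-[(triisopropylsilyl)oxy]-4-{[(triisopropylsilyl)oxy]methyl}phenyl}oxiran-2-yl]methyl acetate; 13 isobutyric anhydride
Product: 15 4-[(2S)-2-(acetoxymethyl)oxiran-2-yl]-3-[(2-methylpropanoyl)oxy]benzyl 2-methylpropanoate, via aryl isobutyrate silyl ether 14 (not isolated)
Conditions: (i-PrCO)2O (8 equiv), Bu4NF (3 equiv, 1 M in THF), THF, 0 °C to rt
Reagents that add atoms: none
Why: One-pot fluoride-mediated desilylative acylation, in which fluoride breaks the aryl O–Si bond first and the benzylic O–Si bond next and each oxyanion is acylated by the large excess of anhydride as soon as it is released, so that no ortho-phenoxide persists beside the oxirane while the acetate and the epoxide should stay intact in the carboxylate-buffered medium.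

Compound list
1 | 4-bromo-3-hydroxybenzoic acid | OC(=O)c1ccc(Br)c(O)c1 | starting material
2 | (4-bromo-3-hydroxyphenyl)methanol | OCc1ccc(Br)c(O)c1 | intermediate
3 | [2-bromo-5-({[tri(propan-2-yl)silyl]oxy}methyl)phenoxy]tri(propan-2-yl)silane | Brc1ccc(CO[Si](C(C)C)(C(C)C)C(C)C)cc1O[Si](C(C)C)(C(C)C)C(C)C | intermediate
4 | 2-chloro-N-methoxy-N-methylacetamide | CON(C)C(=O)CCl | starting material
5 | {2-[(triisopropylsilyl)oxy]-4-{[(triisopropylsilyl)oxy]methyl}phenyl}lithium (aryllithium) | [Li]c1ccc(CO[Si](C(C)C)(C(C)C)C(C)C)cc1O[Si](C(C)C)(C(C)C)C(C)C | intermediate (not isolated)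
6 | lithium 2-chloro-1-[methoxy(methyl)amino]-1-{2-[(triisopropylsilyl)oxy]-4-{[(triisopropylsilyl)oxy]methyl}phenyl}ethan-1-olate (racemic tetrahedral adduct) | [Li]OC(CCl)(N(C)OC)c1ccc(CO[Si](C(C)C)(C(C)C)C(C)C)cc1O[Si](C(C)C)(C(C)C)C(C)C | intermediate (not isolated)
7 | 2-chloro-1-{2-[(triisopropylsilyl)oxy]-4-{[(triisopropylsilyl)oxy]methyl}phenyl}ethan-1-one | ClCC(=O)c1ccc(CO[Si](C(C)C)(C(C)C)C(C)C)cc1O[Si](C(C)C)(C(C)C)C(C)C | intermediate
8 | 2-oxo-2-{2-[(triisopropylsilyl)oxy]-4-{[(triisopropylsilyl)oxy]methyl}phenyl}ethyl acetate | CC(=O)OCC(=O)c1ccc(CO[Si](C(C)C)(C(C)C)C(C)C)cc1O[Si](C(C)C)(C(C)C)C(C)C | intermediate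
9 | trimethylsulfoxonium iodide | C[S+](C)(C)=O.[I-] | starting material
10 | dimethyloxosulfonium methylide | C[S+](C)(=O)[CH2-] | intermediate (not isolated)
11 | (2R)-1-acetoxy-3-(dimethyloxosulfonio)-2-{2-[(triisopropylsilyl)oxy]-4-{[(triisopropylsilyl)oxy]methyl}phenyl}propan-2-olate (sulfoxonium betaine) | CC(=O)OC[C@@]([O-])(C[S+](C)(C)=O)c1ccc(CO[Si](C(C)C)(C(C)C)C(C)C)cc1O[Si](C(C)C)(C(C)C)C(C)C | intermediate (not isolated)
12 | [(2S)-2-{2-[(triisopropylsilyl)oxy]-4-{[(triisopropylsilyl)oxy]methyl}phenyl}oxiran-2-yl]methyl acetate | CC(=O)OC[C@]1(c2ccc(CO[Si](C(C)C)(C(C)C)C(C)C)cc2O[Si](C(C)C)(C(C)C)C(C)C)CO1 | intermediate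
13 | isobutyric anhydride (2-methylpropanoic anhydride) | CC(C)C(=O)OC(=O)C(C)C | starting material
14 | 2-[(2S)-2-(acetoxymethyl)oxiran-2-yl]-5-{[(triisopropylsilyl)oxy]methyl}phenyl 2-methylpropanoate | CC(=O)OC[C@]1(c2ccc(CO[Si](C(C)C)(C(C)C)C(C)C)cc2OC(=O)C(C)C)CO1 | intermediate (not isolated)
15 | 4-[(2S)-2-(acetoxymethyl)oxiran-2-yl]-3-[(2-methylpropanoyl)oxy]benzyl 2-methylpropanoate | CC(=O)OC[C@]1(c2ccc(COC(=O)C(C)C)cc2OC(=O)C(C)C)CO1 | target

Total step count: 6. Longest linear sequence: 6 steps (1 to 15); the ylide 10 is made and consumed within step 5.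

Steps most likely to fail

1. Step 5 (the labelled step). The ketone may be deprotonated at the CH2OAc carbon, which consumes ylide and can trigger acetyl migration through the enolate. An uncatalysed methylene transfer to this activated ketone may lower the enantiomeric purity. The catalyst may also discriminate the two flanks poorly, because CH2OAc is larger and more Lewis basic than methyl and the ortho silyloxy group twists the aryl ring. The fallback uses known chemistry only, sets out from 8 and comes back at 12.
   - Wittig methylenation of 8 (Ph3PCH3Br, t-BuOK, THF, 0 °C) should give the allyl acetate 2-{2-[(triisopropylsilyl)oxy]-4-{[(triisopropylsilyl)oxy]methyl}phenyl}prop-2-en-1-yl acetate F1.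
   - Reductive removal of the acetyl group with i-Bu2AlH (CH2Cl2, −78 °C) should give the allylic alcohol 2-{2-[(triisopropylsilyl)oxy]-4-{[(triisopropylsilyl)oxy]methyl}phenyl}prop-2-en-1-ol F2.
   - Sharpless asymmetric epoxidation (Ti(O-i-Pr)4, D-(−)-diethyl tartrate, t-BuOOH, molecular sieves 4 Å, CH2Cl2, −20 °C) should give the epoxy alcohol [(2R)-2-{2-[(triisopropylsilyl)oxy]-4-{[(triisopropylsilyl)oxy]methyl}phenyl}oxiran-2-yl]methanol F3. This tartrate enantiomer is taken to be the one that gives (R)-glycidol from allyl alcohol. A Payne rearrangement of this alcohol would be degenerate and return the same enantiomer.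
   - Acetylation (Ac2O, pyridine, DMAP, CH2Cl2, 0 °C) gives 12. The descriptor changes from R to S only because CH2OAc outranks the ring CH2 whereas CH2OH does not; the stereocentre is not touched.

2. Step 6. Cleavage of the benzylic silyl ether may stall because the anhydride ties up fluoride as acyl fluoride. The acetate may be lost and replaced by isobutyrate. The oxirane may be opened by fluoride, by carboxylate or by a phenoxide that escapes acylation. The fallback separates the two exchanges, sets out from 12 and comes back at 15.
   - CsF with isobutyric anhydride in DMF (0 °C to rt) should exchange only the aryl silyl ether and give 14 as an isolated compound.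
   - With the phenol already esterified, Et3N·3HF in THF at rt should free the benzylic alcohol 2-[(2S)-2-(acetoxymethyl)oxiran-2-yl]-5-(hydroxymethyl)phenyl 2-methylpropanoate F4.
   - Acylation with isobutyric anhydride, pyridine and DMAP (CH2Cl2, 0 °C) then gives 15.

3. Step 3. The ortho silyl group may migrate from oxygen to carbon in the aryllithium if the temperature rises. The aryllithium may deprotonate the chloroacetamide or attack its C–Cl bond. The bromine–lithium exchange may be incomplete. The fallback avoids organolithium chemistry, sets out from 3 and comes back at 8.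
   - Stille coupling of 3 with tributyl(1-ethoxyvinyl)stannane (Pd(PPh3)4, toluene, 100 °C) should give the enol ether [2-(1-ethoxyethenyl)-5-({[triisopropylsilyl]oxy}methyl)phenoxy]triisopropylsilane F5.
   - N-Bromosuccinimide in THF/H2O at 0 °C should convert it directly into the bromomethyl ketone 2-bromo-1-{2-[(triisopropylsilyl)oxy]-4-{[(triisopropylsilyl)oxy]methyl}phenyl}ethan-1-one F6.
   - Displacement with KOAc in acetone, as in step 4, gives 8.

Further compounds
F1 | step 5 | 2-{2-[(triisopropylsilyl)oxy]-4-{[(triisopropylsilyl)oxy]methyl}phenyl}prop-2-en-1-yl acetate | CC(=O)OCC(=C)c1ccc(CO[Si](C(C)C)(C(C)C)C(C)C)cc1O[Si](C(C)C)(C(C)C)C(C)C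
F2 | step 5 | 2-{2-[(triisopropylsilyl)oxy]-4-{[(triisopropylsilyl)oxy]methyl}phenyl}prop-2-en-1-ol | OCC(=C)c1ccc(CO[Si](C(C)C)(C(C)C)C(C)C)cc1O[Si](C(C)C)(C(C)C)C(C)C
F3 | step 5 | [(2R)-2-{2-[(triisopropylsilyl)oxy]-4-{[(triisopropylsilyl)oxy]methyl}phenyl}oxiran-2-yl]methanol | OC[C@]1(c2ccc(CO[Si](C(C)C)(C(C)C)C(C)C)cc2O[Si](C(C)C)(C(C)C)C(C)C)CO1
F4 | step 6 | 2-[(2S)-2-(acetoxymethyl)oxiran-2-yl]-5-(hydroxymethyl)phenyl 2-methylpropanoate | CC(=O)OC[C@]1(c2ccc(CO)cc2OC(=O)C(C)C)CO1
F5 | step 3 | [2-(1-ethoxyethenyl)-5-({[triisopropylsilyl]oxy}methyl)phenoxy]triisopropylsilane | CCOC(=C)c1ccc(CO[Si](C(C)C)(C(C)C)C(C)C)cc1O[Si](C(C)C)(C(C)C)C(C)C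
F6 | step 3 | 2-bromo-1-{2-[(triisopropylsilyl)oxy]-4-{[(triisopropylsilyl)oxy]methyl}phenyl}ethan-1-one | BrCC(=O)c1ccc(CO[Si](C(C)C)(C(C)C)C(C)C)cc1O[Si](C(C)C)(C(C)C)C(C)C
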